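**Plan**
- **Feature:** the benzene ring carries five substituents in a row (C1 CH2-pyrone, C2 acetyl, C3 OH, C4 OH, C5 OMe) and one hydrogen (C6). C1/C2 are an acceptor pair, matching an acetyl alkyne. C3–C6 are a donor run ending in CH, matching a 1,2,3-trioxygenated butadiene with a free CH2 end.
- **Cuts:** first the three O-benzyl bonds, then arene bonds C6–C1 and C3–C2 ([4+2]). The ynone is cut at C(sp)–acetyl. The pyrone is cut at O1–C2 (lactone), C5–C6 (dianion acylation) and C3–CH2 (acetoacetate alkylation). The diene is cut at O–Si, at the C3 enol ether and at C2–OBn.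
- **Forward order:** the pyrone ring closes first (step 5) and its propargyl arm becomes the ynone (steps 7–8). The diene is made in parallel (steps 9–12). The benzene ring closes last (step 13), and hydrogenolysis ends the route.
- **Stereochemistry:** the only stereocentre, the (S)-carbinol carbon of the side chain, comes from ethyl (S)-3-hydroxybutanoate. Its C–O and C–H bonds are never broken.

Key step: step 13

Remark: stereocentres that are labile or vanish later (C2 of 6 and 8, the ketal carbon of 20) and the alkene geometry of 17 and 19 are left unspecified, because none of them reaches the target.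

**Step 1**
Reactants: 1 ethyl (S)-3-hydroxybutanoate
Product: 2 ethyl (S)-3-(benzyloxy)butanoate
Conditions: BnOC(=NH)CCl3, TfOH (cat.), cyclohexane/CH2Cl2, 0 °C → rt
Reagents that add atoms: benzyl 2,2,2-trichloroacetimidate, N=C(OCc1ccccc1)C(Cl)(Cl)Cl
Why: Acid-catalysed benzyl transfer from the trichloroacetimidate avoids the basic conditions that would cause retro-aldol or β-elimination, and the C–O bond at the stereocentre is untouched, so (S) is retained.

**Step 2**
Reactants: 2 ethyl (S)-3-(benzyloxy)butanoate
Product: 3 (S)-3-(benzyloxy)-N-methoxy-N-methylbutanamide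
Conditions: MeNH(OMe)·HCl, i-PrMgCl, THF, −20 → 0 °C
Reagents that add atoms: N,O-dimethylhydroxylamine hydrochloride, CNOC.Cl
Why: Weinreb amidation of an ester with the chloromagnesium amide made in the flask is fast below 0 °C, and this weakly basic nucleophile should not expel the β-benzyloxy group.

**Step 3**
Reactants: 4 ethyl acetoacetate (in excess), 5 3-bromo-1-(trimethylsilyl)prop-1-yne
Product: 6 ethyl 2-acetyl-5-(trimethylsilyl)pent-4-ynoate
Conditions: K2CO3, acetone, reflux
Reagents that add atoms: none
Why: This is an acetoacetic ester C-alkylation (SN2) with a reactive propargylic bromide, in which the silyl cap removes the acidic alkyne C–H ahead of the dianion step and the new methine centre is labile and later becomes sp2.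

**Step 4**
Reactants: 6 ethyl 2-acetyl-5-(trimethylsilyl)pent-4-ynoate, 3 (S)-3-(benzyloxy)-N-methoxy-N-methylbutanamide
Product: 8 ethyl (7S)-7-(benzyloxy)-3,5-dioxo-2-[3-(trimethylsilyl)prop-2-yn-1-yl]octanoate, via dilithio dianion 7 (not isolated)
Conditions: LDA (2.1 equiv per 6), THF, −78 → 0 °C; then 3, −78 → −20 °C; 1 M HCl quench
Reagents that add atoms: none
Why: In this γ-acylation of a β-keto ester dianion (Weiler dianion chemistry) the more basic terminal CH2 carbanion attacks the Weinreb amide, and the chelated tetrahedral adduct survives until the quench, so neither over-addition nor proton drain by the product should occur.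

**Step 5**
Reactants: 8 ethyl (7S)-7-(benzyloxy)-3,5-dioxo-2-[3-(trimethylsilyl)prop-2-yn-1-yl]octanoate
Product: 9 6-[(2S)-2-(benzyloxy)propyl]-4-hydroxy-3-[3-(trimethylsilyl)prop-2-yn-1-yl]-2H-pyran-2-one
Conditions: DBU (1.1 equiv), toluene, 60 °C; then 1 M HCl
Reagents that add atoms: none
Why: Base-mediated lactonisation of a 3,5-dioxo ester (the C5 enolate oxygen attacks the ester) is the standard entry to 3-alkyl-4-hydroxy-2-pyrones, and because substrate and product rest as delocalised anions the CH2 next to the carbinol carbon is not deprotonated, so the benzyloxy group should stay.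

**Step 6**
Reactants: 9 6-[(2S)-2-(benzyloxy)propyl]-4-hydroxy-3-[3-(trimethylsilyl)prop-2-yn-1-yl]-2H-pyran-2-one
Product: 10 4-(benzyloxy)-6-[(2S)-2-(benzyloxy)propyl]-3-[3-(trimethylsilyl)prop-2-yn-1-yl]-2H-pyran-2-one
Conditions: BnOH, PPh3, DIAD, THF, 0 °C → rt
Reagents that add atoms: benzyl alcohol, OCc1ccccc1
Why: Mitsunobu etherification suits the acidic pyrone enol, is known to alkylate 4-hydroxy-2-pyrones at O4 rather than at O2 or C3, and is neutral, so the silyl alkyne and the β-benzyloxy side chain are not at risk.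

**Step 7**
Reactants: 10 4-(benzyloxy)-6-[(2S)-2-(benzyloxy)propyl]-3-[3-(trimethylsilyl)prop-2-yn-1-yl]-2H-pyran-2-one
Product: 11 4-(benzyloxy)-6-[(2S)-2-(benzyloxy)propyl]-3-(prop-2-yn-1-yl)-2H-pyran-2-one
Conditions: TBAF, AcOH (equimolar), THF, 0 °C
Reagents that add atoms: none
Why: This is a fluoride-induced protodesilylation of an alkynylsilane, and the acetic acid buffer suppresses base-induced elimination in the side chain and propargyl–allenyl isomerisation.

**Step 8**
Reactants: 11 4-(benzyloxy)-6-[(2S)-2-(benzyloxy)propyl]-3-(prop-2-yn-1-yl)-2H-pyran-2-one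
Product: 12 4-(benzyloxy)-6-[(2S)-2-(benzyloxy)propyl]-3-(4-oxopent-2-yn-1-yl)-2H-pyran-2-one
Conditions: AcCl (slow addition), PdCl2(PPh3)2 (cat.), CuI (cat.), Et3N (1.1 equiv), THF, rt
Reagents that add atoms: acetyl chloride, CC(=O)Cl
Why: The acyl Sonogashira coupling forms the copper acetylide with only a tertiary amine, and so avoids a lithium acetylide, which neither the acidic C6 side-chain protons (E1cB loss of benzyl oxide) nor the lactone would tolerate.

**Step 9**
Reactants: 13 methyl acetoacetate
Product: 14 methyl 2-diazo-3-oxobutanoate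
Conditions: p-ABSA, Et3N, MeCN, 0 °C → rt
Reagents that add atoms: 4-acetamidobenzenesulfonyl azide, CC(=O)Nc1ccc(cc1)S(=O)(=O)N=[N+]=[N-]
Why: Regitz diazo transfer to an active methylene compound is general for β-keto esters.

**Step 10**
Reactants: 14 methyl 2-diazo-3-oxobutanoate
Product: 15 methyl 2-(benzyloxy)-3-oxobutanoate
Conditions: BnOH, Rh2(OAc)4 (1 mol %), ClCH2CH2Cl, 80 °C
Reagents that add atoms: benzyl alcohol, OCc1ccccc1
Why: Rhodium-carbenoid O–H insertion of a 2-diazo-1,3-dicarbonyl compound into an alcohol places the benzyloxy group on C2 without the deacylation and rearrangement problems of alkoxide displacement on an α-halo keto ester.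

**Step 11**
Reactants: 15 methyl 2-(benzyloxy)-3-oxobutanoate
Product: 17 methyl 2-(benzyloxy)-3-methoxybut-2-enoate (E/Z mixture), via dimethyl ketal 16 (not isolated)
Conditions: HC(OMe)3, H2SO4 (cat.), MeOH, 50 °C; then TsOH (cat.), toluene, 110 °C, MeOH distilled off
Reagents that add atoms: trimethyl orthoformate, COC(OC)OC
Why: Orthoformate ketalisation followed by acid-catalysed loss of methanol is the standard preparation of 3-methoxycrotonates, and the geometry or position of the new double bond does not matter because every isomer gives the same extended enolate in step 12.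

**Step 12**
Reactants: 17 methyl 2-(benzyloxy)-3-methoxybut-2-enoate
Product: 19 2-(benzyloxy)-1,3-dimethoxy-1-(trimethylsilyloxy)buta-1,3-diene, via lithium dienolate 18 (not isolated)
Conditions: LDA, THF, −78 °C; TMSCl, −78 → 0 °C; pentane, filtration, no aqueous work-up
Reagents that add atoms: chlorotrimethylsilane, C[Si](C)(C)Cl
Why: Kinetic γ-deprotonation of a 3-methoxybut-2-enoate and O-silylation of the extended enolate is the established preparation of Brassard-type 1-methoxy-1-silyloxy dienes.

**Step 13**
Reactants: 12 4-(benzyloxy)-6-[(2S)-2-(benzyloxy)propyl]-3-(4-oxopent-2-yn-1-yl)-2H-pyran-2-one, 19 2-(benzyloxy)-1,3-dimethoxy-1-(trimethylsilyloxy)buta-1,3-diene (in excess)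
Product: 22 3-{[2-acetyl-4-(benzyloxy)-3-hydroxy-5-methoxyphenyl]methyl}-4-(benzyloxy)-6-[(2S)-2-(benzyloxy)propyl]-2H-pyran-2-one (tri-O-benzyl penicanesin D), via cyclohexa-1,4-diene cycloadduct 20 (not isolated), via aryl trimethylsilyl ether 21 (not isolated)
Conditions: toluene (concentrated), 110 °C, sealed tube, Ar; then 1 M HCl, THF, rt
Reagents that add atoms: none
Why: The unsubstituted CH2 end of 19 carries the largest HOMO coefficient of this vinylogous silyl ketene acetal and bonds first to the alkyne carbon β to the ketone of 12 (future C1), after which the ketene-acetal carbon closes onto the α-carbon (future C2), a normal-electron-demand, strongly asynchronous intermolecular [4+2] cycloaddition that gives 20. In 20 the mixed ketal carbon C3 and the CH2 group C6 sit 1,4 to each other, so methanol is lost by 1,4-elimination to give 21, and the acidic work-up removes silicon to leave the phenol hydrogen-bonded to the acetyl oxygen. The closest known reaction is the benzannulation of Brassard-type 1-alkoxy-1-silyloxydienes, contiguously trioxygenated ones included, with acetylenic ketones and esters to give ortho-hydroxyaryl carbonyl compounds. The one ring formed, the six-membered carbocycle, is closed by the cycloaddition itself through bonds C6–C1 and C3–C2, with no further cyclisation involved. No lasting stereocentre is created, since the ketal carbon of 20 becomes planar on aromatisation, and the (S)-centre is a remote spectator under neutral thermal conditions. The step needs head-to-tail regioselectivity, which the matched polarisation of ynone and ketene acetal supplies, and chemoselectivity for the ynone over the pyrone, which is secured because the 4-benzyloxy donor and the full substitution at C3 make the pyrone C=C bonds poor dienophiles while its own diene termini cannot reach the alkyne across a one-carbon tether.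

**Step 14**
Reactants: 22 tri-O-benzyl penicanesin D
Product: 23 penicanesin D, 3-[(2-acetyl-3,4-dihydroxy-5-methoxyphenyl)methyl]-4-hydroxy-6-[(2S)-2-hydroxypropyl]-2H-pyran-2-one
Conditions: H2 (1 atm), 10% Pd/C, EtOAc/EtOH, rt; work-up under Ar
Reagents that add atoms: none
Why: Catalytic hydrogenolysis cleaves the three O–CH2Ph bonds on the benzyl side, so the carbinol configuration is kept, while the chelated aryl ketone and the 4-hydroxy-2-pyrone are reduced only under far more forcing conditions.

**Compound list**
1 | ethyl (S)-3-hydroxybutanoate | CCOC(=O)C[C@H](C)O | starting material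
2 | ethyl (S)-3-(benzyloxy)butanoate | CCOC(=O)C[C@H](C)OCc1ccccc1 | intermediate
3 | (S)-3-(benzyloxy)-N-methoxy-N-methylbutanamide | CON(C)C(=O)C[C@H](C)OCc1ccccc1 | intermediate
4 | ethyl acetoacetate | CCOC(=O)CC(C)=O | starting material
5 | 3-bromo-1-(trimethylsilyl)prop-1-yne | C[Si](C)(C)C#CCBr | starting material
6 | ethyl 2-acetyl-5-(trimethylsilyl)pent-4-ynoate | CCOC(=O)C(CC#C[Si](C)(C)C)C(C)=O | intermediate
7 | dilithio dianion of 6 (not isolated) | [Li+].[Li+].CCOC(=O)C(CC#C[Si](C)(C)C)=C([O-])[CH2-] | intermediate
8 | ethyl (7S)-7-(benzyloxy)-3,5-dioxo-2-[3-(trimethylsilyl)prop-2-yn-1-yl]octanoate | CCOC(=O)C(CC#C[Si](C)(C)C)C(=O)CC(=O)C[C@H](C)OCc1ccccc1 | intermediate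
9 | 6-[(2S)-2-(benzyloxy)propyl]-4-hydroxy-3-[3-(trimethylsilyl)prop-2-yn-1-yl]-2H-pyran-2-one | C[Si](C)(C)C#CCc1c(O)cc(C[C@H](C)OCc2ccccc2)oc1=O | intermediate
10 | 4-(benzyloxy)-6-[(2S)-2-(benzyloxy)propyl]-3-[3-(trimethylsilyl)prop-2-yn-1-yl]-2H-pyran-2-one | C[Si](C)(C)C#CCc1c(OCc2ccccc2)cc(C[C@H](C)OCc2ccccc2)oc1=O | intermediate
11 | 4-(benzyloxy)-6-[(2S)-2-(benzyloxy)propyl]-3-(prop-2-yn-1-yl)-2H-pyran-2-one | C#CCc1c(OCc2ccccc2)cc(C[C@H](C)OCc2ccccc2)oc1=O | intermediate
12 | 4-(benzyloxy)-6-[(2S)-2-(benzyloxy)propyl]-3-(4-oxopent-2-yn-1-yl)-2H-pyran-2-one | CC(=O)C#CCc1c(OCc2ccccc2)cc(C[C@H](C)OCc2ccccc2)oc1=O | intermediate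
13 | methyl acetoacetate | COC(=O)CC(C)=O | starting material
14 | methyl 2-diazo-3-oxobutanoate | COC(=O)C(=[N+]=[N-])C(C)=O | intermediate
15 | methyl 2-(benzyloxy)-3-oxobutanoate | COC(=O)C(OCc1ccccc1)C(C)=O | intermediate
16 | methyl 2-(benzyloxy)-3,3-dimethoxybutanoate (not isolated) | COC(=O)C(OCc1ccccc1)C(C)(OC)OC | intermediate
17 | methyl 2-(benzyloxy)-3-methoxybut-2-enoate (E/Z mixture) | COC(=O)C(OCc1ccccc1)=C(C)OC | intermediate
18 | lithium dienolate of 17 (not isolated) | [Li+].C=C(OC)C(OCc1ccccc1)=C(OC)[O-] | intermediate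
19 | 2-(benzyloxy)-1,3-dimethoxy-1-(trimethylsilyloxy)buta-1,3-diene | C=C(OC)C(OCc1ccccc1)=C(OC)O[Si](C)(C)C | intermediate
20 | 3-{[2-acetyl-4-(benzyloxy)-3,5-dimethoxy-3-(trimethylsilyloxy)cyclohexa-1,4-dien-1-yl]methyl}-4-(benzyloxy)-6-[(2S)-2-(benzyloxy)propyl]-2H-pyran-2-one (not isolated) | COC1=C(OCc2ccccc2)C(OC)(O[Si](C)(C)C)C(C(C)=O)=C(Cc2c(OCc3ccccc3)cc(C[C@H](C)OCc3ccccc3)oc2=O)C1 | intermediate
21 | 3-{[2-acetyl-4-(benzyloxy)-5-methoxy-3-(trimethylsilyloxy)phenyl]methyl}-4-(benzyloxy)-6-[(2S)-2-(benzyloxy)propyl]-2H-pyran-2-one (not isolated) | COc1cc(Cc2c(OCc3ccccc3)cc(C[C@H](C)OCc3ccccc3)oc2=O)c(C(C)=O)c(O[Si](C)(C)C)c1OCc1ccccc1 | intermediate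
22 | 3-{[2-acetyl-4-(benzyloxy)-3-hydroxy-5-methoxyphenyl]methyl}-4-(benzyloxy)-6-[(2S)-2-(benzyloxy)propyl]-2H-pyran-2-one | COc1cc(Cc2c(OCc3ccccc3)cc(C[C@H](C)OCc3ccccc3)oc2=O)c(C(C)=O)c(O)c1OCc1ccccc1 | intermediate
23 | penicanesin D, 3-[(2-acetyl-3,4-dihydroxy-5-methoxyphenyl)methyl]-4-hydroxy-6-[(2S)-2-hydroxypropyl]-2H-pyran-2-one | COc1cc(Cc2c(O)cc(C[C@H](C)O)oc2=O)c(C(C)=O)c(O)c1O | target

**Total step count:** 14
**Longest linear sequence:** 9 steps (1, 2, 4, 5, 6, 7, 8, 13, 14)

**Steps most likely to fail**

1. **Step 13.**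
   - What may go wrong: a fully substituted ketene-acetal diene may add to a disubstituted alkyne so slowly that thermal decay and adventitious hydrolysis of the diene win.
   - Fallback: setting out from 12, a catalytic amount of Et3N in CH2Cl2 shifts a propargylic hydrogen and gives the allenyl ketone F1. Its Cα=Cβ bond is strained, sterically open and a better dienophile.
   - Diene 19 should add to it at or slightly above room temperature with the same orientation (CH2 terminus to the central allene carbon), giving the alkylidenecyclohexene adduct F2.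
   - Dilute acid then removes methanol and moves the exocyclic double bond into the ring (isotoluene-to-arene tautomerisation) to give 21. It also cleaves the silyl ether, which brings the material back to the route at 22.
   - This is the allene version of the same benzannulation, known from allenoates and allenedicarboxylates with silyloxy dienes. It also means that partial isomerisation of 12 in step 8 would not be lost material.

2. **Step 8.**
   - What may go wrong: acetyl chloride may be consumed as ketene by the amine, and the amine may shift the skipped ynone towards its allenyl isomer.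
   - Fallback: setting out from 10 (step 7 is then skipped), (Bu3Sn)2O with catalytic TBAF in THF at 60 °C exchanges silicon for tin and gives the alkynylstannane F3.
   - Palladium-catalysed Stille acylation of F3 with acetyl chloride (PdCl2(PPh3)2, ClCH2CH2Cl, 60 °C) runs without any base and rejoins the route at 12.

3. **Step 4.**
   - What may go wrong: proton transfer from the α-CH2 of the amide to the strongly basic dianion, followed by E1cB loss of benzyl oxide, or simply incomplete acylation.
   - Fallback: setting out from 3, DIBAL-H (THF, −78 °C) gives (S)-3-(benzyloxy)butanal F4.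
   - Dianion 7 adds to this far more electrophilic partner within minutes at −78 °C (aldol-type addition) to give the δ-hydroxy-β-keto ester F5 as an epimer mixture.
   - Dess–Martin oxidation of the carbinol returns the material to the route at 8.

**Further compounds**
F1 | step 13 | 4-(benzyloxy)-6-[(2S)-2-(benzyloxy)propyl]-3-(4-oxopenta-1,2-dien-1-yl)-2H-pyran-2-one (allene axis unassigned) | CC(=O)C=C=Cc1c(OCc2ccccc2)cc(C[C@H](C)OCc2ccccc2)oc1=O
F2 | step 13 | 3-{[2-acetyl-4-(benzyloxy)-3,5-dimethoxy-3-(trimethylsilyloxy)cyclohex-4-en-1-ylidene]methyl}-4-(benzyloxy)-6-[(2S)-2-(benzyloxy)propyl]-2H-pyran-2-one | COC1=C(OCc2ccccc2)C(OC)(O[Si](C)(C)C)C(C(C)=O)C(=Cc2c(OCc3ccccc3)cc(C[C@H](C)OCc3ccccc3)oc2=O)C1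
F3 | step 8 | 4-(benzyloxy)-6-[(2S)-2-(benzyloxy)propyl]-3-[3-(tributylstannyl)prop-2-yn-1-yl]-2H-pyran-2-one | CCCC[Sn](CCCC)(CCCC)C#CCc1c(OCc2ccccc2)cc(C[C@H](C)OCc2ccccc2)oc1=O
F4 | step 4 | (S)-3-(benzyloxy)butanal | O=CC[C@H](C)OCc1ccccc1
F5 | step 4 | ethyl (7S)-7-(benzyloxy)-5-hydroxy-3-oxo-2-[3-(trimethylsilyl)prop-2-yn-1-yl]octanoate (epimers at C2 and C5) | CCOC(=O)C(CC#C[Si](C)(C)C)C(=O)CC(O)C[C@H](C)OCc1ccccc1
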